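**Retrosynthetic overview**

1. Locants: bicyclo[3.3.1]nonane with C1 (bridgehead C–OH), C2, C3 (N), C4 (OH), C5 (bridgehead C–H), C6 (OMe), C7–C8 (oxirane), C9 (bridging C=O). Ring A = C1–C5 + C9, ring B = C5–C8 + C1 + C9. "Exo" = the face of ring B turned toward C9 and away from C3.
2. Feature used: C1 is an oxygen-bearing quaternary carbon between the C9 ketone and C8, and C8 can enter as a second ketone. Ring B (C8–C1–C9) is therefore a hidden prochiral 2-alkoxycyclohexane-1,3-dione whose two carbonyls are told apart when ring A closes.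
3. Key disconnection (C1–C2 and C4–C5): Michael addition of 2-(4-methoxybenzyloxy)cyclohexane-1,3-dione to 2-phthalimidoacrolein, then amino-acid-catalysed desymmetrising aldol of C5 onto the C4 aldehyde. This sets C1, C3, C4 and C5.
4. The only enolisable ketone (C8) is then converted into the C6–OMe/C7–C8 oxirane array: desaturation, exo epoxidation, Wharton transposition, N-acylation, C6–OH-directed epoxidation, O-methylation, deprotection.
5. Ring order: ring B (bought as the dione) → ring A (key step) → oxirane (step 11).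

Key step: step 5

Remark (assumption on the chemistry): hydrazine cannot be kept away from a phthalimide, so the Wharton step is planned to remove the phthaloyl group in the same operation, and the freed amine is acylated before the remaining oxygen chemistry.

**Route**

Step 1
Reactants: 1 cyclohexane-1,3-dione
Product: 2 2-diazocyclohexane-1,3-dione
Conditions: 4-acetamidobenzenesulfonyl azide (1.1 equiv), Et3N (1.2 equiv), MeCN, 0 → 25 °C
Reagents that add atoms: 4-acetamidobenzenesulfonyl azide (p-ABSA), CC(=O)Nc1ccc(cc1)S(=O)(=O)N=[N+]=[N-]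
Why: Regitz diazo transfer to the doubly activated methylene of a 1,3-dione proceeds readily under amine base, and the sulfonamide by-product is removed by filtration and a basic wash.

Step 2
Reactants: 2 2-diazocyclohexane-1,3-dione; 3 4-methoxybenzyl alcohol
Product: 4 2-[(4-methoxybenzyl)oxy]cyclohexane-1,3-dione (present as its enol tautomer)
Conditions: Rh2(OAc)4 (1 mol %), 3 (3 equiv), 1,2-dichloroethane, 70 °C, slow addition of 2
Reagents that add atoms: none
Why: The dirhodium carbenoid of an acceptor/acceptor diazo compound inserts into the O–H bond of a primary alcohol (carbenoid O–H insertion through an oxonium ylide and proton shift), and slow addition into excess alcohol should suppress carbene dimerisation and rearrangement.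

Step 3
Reactants: 5 N-(2,2-diethoxyethyl)phthalimide (phthalimidoacetaldehyde diethyl acetal)
Product: 6 phthalimidoacetaldehyde
Conditions: 2 M aq HCl, THF, 50 °C
Reagents that add atoms: water, O
Why: Acid-catalysed acetal hydrolysis frees the aldehyde, and the imide is inert to dilute aqueous acid at this temperature.

Step 4
Reactants: 6 phthalimidoacetaldehyde
Product: 7 2-phthalimidoacrolein
Conditions: 37% aq CH2O (1.2 equiv), pyrrolidine (10 mol %), propionic acid (10 mol %), i-PrOH, 45 °C; used fresh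
Reagents that add atoms: formaldehyde, C=O
Why: Amine-catalysed α-methylenation (Mannich condensation with formaldehyde followed by elimination of the amine) converts an enolisable aldehyde into the 2-substituted acrolein, and the fully substituted imide nitrogen leaves no N–H to tautomerise.

Step 5
Reactants: 4 2-[(4-methoxybenzyl)oxy]cyclohexane-1,3-dione; 7 2-phthalimidoacrolein
Product: 9 (1S,3S,4R,5R)-4-hydroxy-1-[(4-methoxybenzyl)oxy]-3-phthalimidobicyclo[3.3.1]nonane-8,9-dione (C3–N equatorial, C4–OH axial on ring A), via triketo aldehyde Michael adduct 8 (not isolated)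
Conditions: 4 (1.0 equiv), 7 (1.2 equiv, slow addition), Et3N (10 mol %), DMSO, 25 °C; then phenylalanine (30 mol %, the enantiomer that gives 9 being chosen by trial), (+)-10-camphorsulfonic acid (20 mol %), 25 → 40 °C
Reagents that add atoms: none
Why: The enol of 4 adds as a carbon nucleophile to the unsubstituted terminus of 7 (C1–C2), phenylalanine then condenses with one ring ketone of 8 to a primary enamine whose C5 attacks the C4 aldehyde (C4–C5), and hydrolysis of the iminium returns the catalyst and leaves the C9 ketone; the closest known reaction type is the amino-acid-catalysed desymmetrising intramolecular aldol of cyclohexanones and 2,2-disubstituted cyclohexane-1,3-diones bearing a 3-oxopropyl arm (Hajos–Parrish-type enamine catalysis with a carboxylic-acid hydrogen bond to the acceptor), known for carbon-substituted diones and simple enals but here applied to a 2-alkoxy dione and an α-imido enal. Ring A closes by a 6-(enolendo)-exo-trig aldol onto the preformed ring B. C1 and C5 are set by which enantiotopic ketone forms the reacting enamine: the quaternary C1 forces the N–Cα bond syn to C5, the carboxylic acid must sit on the enamine face that carries the C2 tether to hydrogen-bond the aldehyde, and only for the ketone leading to (1S,5R) can the chosen enantiomer of the acid then turn its Cα–H rather than its benzyl group toward C5–H. C4 is set by the same hydrogen bond, which holds the aldehyde oxygen over C9 in a chair-like transition state and makes the new hydroxyl axial on ring A. C3 is set dynamically: the α-phthalimido aldehyde centre should epimerise through its enol faster than the ring closes, and the chair places the phthalimide equatorial, away from the endo hydrogen on C7. The step needs C- over O-alkylation in the Michael stage (the O-adduct forms reversibly and drains to 8) and ketone-enamine over aldehyde-enamine reactivity (the aldehyde enamine could only close a four-membered ring and merely helps C3 to equilibrate).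

Step 6
Reactants: 9 (1S,3S,4R,5R)-4-hydroxy-1-[(4-methoxybenzyl)oxy]-3-phthalimidobicyclo[3.3.1]nonane-8,9-dione
Product: 10 4,8-bis(tert-butyldimethylsilyloxy)-1-[(4-methoxybenzyl)oxy]-3-phthalimidobicyclo[3.3.1]non-7-en-9-one (C4 silyl ether plus C8 silyl enol ether; C1, C3, C4, C5 as in 9)
Conditions: TBSOTf (3.0 equiv), Et3N (5 equiv), CH2Cl2, −20 → 25 °C
Reagents that add atoms: tert-butyldimethylsilyl trifluoromethanesulfonate (TBSOTf), CC(C)(C)[Si](C)(C)OS(=O)(=O)C(F)(F)F
Why: Soft enolisation with silyl triflate and amine can only enolise C8 toward C7, because C1 is quaternary and an enol at C9 would put a double bond at a bridgehead, and the same reagent caps the C4 alcohol, which blocks retro-aldol opening in the basic steps that follow.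

Step 7
Reactants: 10 4,8-bis(tert-butyldimethylsilyloxy)-1-[(4-methoxybenzyl)oxy]-3-phthalimidobicyclo[3.3.1]non-7-en-9-one
Product: 11 4-(tert-butyldimethylsilyloxy)-1-[(4-methoxybenzyl)oxy]-3-phthalimidobicyclo[3.3.1]non-6-ene-8,9-dione (C6=C7 enone; C1, C3, C4, C5 as in 9)
Conditions: Pd(OAc)2 (1.2 equiv), MeCN, 40 °C
Reagents that add atoms: none
Why: Saegusa–Ito oxidation, in which the silyl enol ether is transmetalated to a palladium enolate that loses the C6 hydrogen by syn β-hydride elimination, gives the enone and leaves the alkyl silyl ether, the benzylic ether and the imide untouched.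

Step 8
Reactants: 11 4-(tert-butyldimethylsilyloxy)-1-[(4-methoxybenzyl)oxy]-3-phthalimidobicyclo[3.3.1]non-6-ene-8,9-dione
Product: 12 6,7-epoxy-4-(tert-butyldimethylsilyloxy)-1-[(4-methoxybenzyl)oxy]-3-phthalimidobicyclo[3.3.1]nonane-8,9-dione (oxirane on the exo face; C1, C3, C4, C5 as in 9)
Conditions: tert-butyl hydroperoxide (5.5 M in decane, 2.0 equiv), DBU (1.2 equiv), CH2Cl2, 0 → 25 °C
Reagents that add atoms: tert-butyl hydroperoxide (TBHP), CC(C)(C)OO
Why: In this Weitz–Scheffer nucleophilic epoxidation the peroxide anion should add axially to C6 from the exo face, since the endo face of ring B is covered by the C2–C4 bridge, and the enolate closes the oxirane on the same face, which fixes C6 and C7.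

Step 9
Reactants: 12 6,7-exo-epoxy-4-(tert-butyldimethylsilyloxy)-1-[(4-methoxybenzyl)oxy]-3-phthalimidobicyclo[3.3.1]nonane-8,9-dione
Product: 14 3-amino-4-(tert-butyldimethylsilyloxy)-6-hydroxy-1-[(4-methoxybenzyl)oxy]bicyclo[3.3.1]non-7-en-9-one (C6–OH exo, axial on ring B; C1, C3, C4, C5 as in 9), via phthalimido allylic alcohol 13 (not isolated)
Conditions: N2H4·H2O (8 equiv), AcOH (2 equiv), degassed MeOH, argon, 0 °C then 25 °C; acetone quench, aq NH4Cl work-up
Reagents that add atoms: none
Why: The Wharton transposition (hydrazone at C8, opening of the C7–O bond to the alkenyl diazene, loss of N2) moves unsaturation to C7=C8 and never breaks the C6–O bond, so the exo configuration at C6 is kept, after which the same reagent should remove the phthaloyl group by Ing–Manske hydrazinolysis; the C9 ketone is flanked by C1 and C5 and any hydrazone formed there reversibly should be returned by exchange with acetone.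

Step 10
Reactants: 14 3-amino-4-(tert-butyldimethylsilyloxy)-6-hydroxy-1-[(4-methoxybenzyl)oxy]bicyclo[3.3.1]non-7-en-9-one; 15 (E)-dodec-2-enoic acid
Product: 17 (E)-N-[4-(tert-butyldimethylsilyloxy)-6-exo-hydroxy-1-[(4-methoxybenzyl)oxy]-9-oxobicyclo[3.3.1]non-7-en-3-yl]dodec-2-enamide (ring stereocentres as in 14), via benzotriazolyl ester 16 (not isolated)
Conditions: 15 (1.1 equiv), N,N'-diisopropylcarbodiimide (1.1 equiv), HOBt (1.1 equiv), CH2Cl2, 0 → 25 °C
Reagents that add atoms: 1-hydroxybenzotriazole (HOBt), On1nnc2ccccc21 (its atoms enter intermediate 16 only)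
Why: Carbodiimide/HOBt amide coupling acylates the primary amine far faster than the hindered secondary C6 alcohol, and the active ester is mild enough to avoid conjugate addition or E/Z isomerisation of the enoyl group.

Step 11
Reactants: 17 (E)-N-[4-(tert-butyldimethylsilyloxy)-6-exo-hydroxy-1-[(4-methoxybenzyl)oxy]-9-oxobicyclo[3.3.1]non-7-en-3-yl]dodec-2-enamide
Product: 18 (E)-N-[7,8-epoxy-4-(tert-butyldimethylsilyloxy)-6-hydroxy-1-[(4-methoxybenzyl)oxy]-9-oxobicyclo[3.3.1]nonan-3-yl]dodec-2-enamide (oxirane and C6–OH both exo, cis to each other)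
Conditions: VO(acac)2 (5 mol %), tert-butyl hydroperoxide (5.5 M in decane, 1.5 equiv), CH2Cl2, 0 → 25 °C
Reagents that add atoms: tert-butyl hydroperoxide (TBHP), CC(C)(C)OO
Why: In this vanadium-catalysed hydroxyl-directed epoxidation the pseudo-axial exo C6–OH binds the vanadium peroxide and delivers oxygen to the exo face of C7=C8, which is also the sterically open face, setting C7 and C8 syn to the C6 oxygen, while the electron-poor enamide alkene should not react.

Step 12
Reactants: 18 (E)-N-[7,8-exo-epoxy-4-(tert-butyldimethylsilyloxy)-6-exo-hydroxy-1-[(4-methoxybenzyl)oxy]-9-oxobicyclo[3.3.1]nonan-3-yl]dodec-2-enamide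
Product: 19 (E)-N-[7,8-exo-epoxy-4-(tert-butyldimethylsilyloxy)-6-exo-methoxy-1-[(4-methoxybenzyl)oxy]-9-oxobicyclo[3.3.1]nonan-3-yl]dodec-2-enamide
Conditions: MeI (20 equiv), Ag2O (5 equiv), 4 Å molecular sieves, CH2Cl2, 35 °C, dark
Reagents that add atoms: iodomethane (MeI), CI
Why: Purdie methylation under neutral silver oxide conditions alkylates the alcohol without deprotonating the secondary amide or opening the oxirane, and a Payne shift is excluded because the C6 oxygen is cis to the oxirane and cannot attack C7 from the rear.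

Step 13
Reactants: 19 (E)-N-[7,8-exo-epoxy-4-(tert-butyldimethylsilyloxy)-6-exo-methoxy-1-[(4-methoxybenzyl)oxy]-9-oxobicyclo[3.3.1]nonan-3-yl]dodec-2-enamide
Product: 20 (E)-N-[7,8-exo-epoxy-4-(tert-butyldimethylsilyloxy)-1-hydroxy-6-exo-methoxy-9-oxobicyclo[3.3.1]nonan-3-yl]dodec-2-enamide
Conditions: DDQ (1.5 equiv), CH2Cl2/pH 7 phosphate buffer (10:1), 0 → 25 °C
Reagents that add atoms: none
Why: Oxidative cleavage of the 4-methoxybenzyl ether (hydride abstraction at the electron-rich benzylic carbon and hydrolysis of the oxocarbenium ion) frees the tertiary C1 alcohol under buffered conditions that spare the silyl ether, the oxirane and the enamide.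

Step 14
Reactants: 20 (E)-N-[7,8-exo-epoxy-4-(tert-butyldimethylsilyloxy)-1-hydroxy-6-exo-methoxy-9-oxobicyclo[3.3.1]nonan-3-yl]dodec-2-enamide
Product: 21 (E)-N-[(1S,3S,4R,5S,6S,7S,8S)-7,8-epoxy-1,4-dihydroxy-6-methoxy-9-oxobicyclo[3.3.1]nonan-3-yl]dodec-2-enamide (CNP0137540.1)
Conditions: HF·pyridine, pyridine, THF, 0 → 25 °C
Reagents that add atoms: none
Why: Pyridine-buffered fluoride desilylation removes the silyl ether under non-basic conditions, so the freed β-hydroxy ketone should not undergo retro-aldol cleavage and the oxirane should survive.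

**Compound list**

1 | cyclohexane-1,3-dione | O=C1CCCC(=O)C1 | starting material
2 | 2-diazocyclohexane-1,3-dione | O=C1CCCC(=O)C1=[N+]=[N-] | intermediate
3 | 4-methoxybenzyl alcohol | COc1ccc(CO)cc1 | starting material
4 | 2-[(4-methoxybenzyl)oxy]cyclohexane-1,3-dione (drawn as the diketone) | O=C1CCCC(=O)C1OCc1ccc(OC)cc1 | intermediate
5 | N-(2,2-diethoxyethyl)phthalimide | CCOC(OCC)CN1C(=O)c2ccccc2C1=O | starting material
6 | phthalimidoacetaldehyde | O=CCN1C(=O)c2ccccc2C1=O | intermediate
7 | 2-phthalimidoacrolein | C=C(C=O)N1C(=O)c2ccccc2C1=O | intermediate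
8 | 2-[(4-methoxybenzyl)oxy]-2-(3-oxo-2-phthalimidopropyl)cyclohexane-1,3-dione (C3 epimers interconvert) | O=CC(CC1(OCc2ccc(OC)cc2)C(=O)CCCC1=O)N1C(=O)c2ccccc2C1=O | intermediate (not isolated)
9 | (1S,3S,4R,5R)-4-hydroxy-1-[(4-methoxybenzyl)oxy]-3-phthalimidobicyclo[3.3.1]nonane-8,9-dione | O=C1c2ccccc2C(=O)N1[C@H]1C[C@@]2(OCc3ccc(OC)cc3)C(=O)[C@@H]([C@H]1O)CCC2=O | intermediate
10 | 4,8-bis(tert-butyldimethylsilyloxy)-1-[(4-methoxybenzyl)oxy]-3-phthalimidobicyclo[3.3.1]non-7-en-9-one | O=C1c2ccccc2C(=O)N1[C@H]1C[C@@]2(OCc3ccc(OC)cc3)C(=O)[C@@H]([C@H]1O[Si](C)(C)C(C)(C)C)CC=C2O[Si](C)(C)C(C)(C)C | intermediate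
11 | 4-(tert-butyldimethylsilyloxy)-1-[(4-methoxybenzyl)oxy]-3-phthalimidobicyclo[3.3.1]non-6-ene-8,9-dione | O=C1c2ccccc2C(=O)N1[C@H]1C[C@@]2(OCc3ccc(OC)cc3)C(=O)[C@@H]([C@H]1O[Si](C)(C)C(C)(C)C)C=CC2=O | intermediate
12 | 6,7-exo-epoxy-4-(tert-butyldimethylsilyloxy)-1-[(4-methoxybenzyl)oxy]-3-phthalimidobicyclo[3.3.1]nonane-8,9-dione | O=C1c2ccccc2C(=O)N1[C@H]1C[C@@]2(OCc3ccc(OC)cc3)C(=O)[C@@H]([C@H]1O[Si](C)(C)C(C)(C)C)[C@@H]3O[C@@H]3C2=O | intermediate
13 | 4-(tert-butyldimethylsilyloxy)-6-exo-hydroxy-1-[(4-methoxybenzyl)oxy]-3-phthalimidobicyclo[3.3.1]non-7-en-9-one | O=C1c2ccccc2C(=O)N1[C@H]1C[C@@]2(OCc3ccc(OC)cc3)C(=O)[C@@H]([C@H]1O[Si](C)(C)C(C)(C)C)[C@H](O)C=C2 | intermediate (not isolated)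
14 | 3-amino-4-(tert-butyldimethylsilyloxy)-6-exo-hydroxy-1-[(4-methoxybenzyl)oxy]bicyclo[3.3.1]non-7-en-9-one | N[C@H]1C[C@@]2(OCc3ccc(OC)cc3)C(=O)[C@@H]([C@H]1O[Si](C)(C)C(C)(C)C)[C@H](O)C=C2 | intermediate
15 | (E)-dodec-2-enoic acid | CCCCCCCCC/C=C/C(=O)O | starting material
16 | benzotriazol-1-yl (E)-dodec-2-enoate | CCCCCCCCC/C=C/C(=O)On1nnc2ccccc12 | intermediate (not isolated)
17 | (E)-N-[4-(tert-butyldimethylsilyloxy)-6-exo-hydroxy-1-[(4-methoxybenzyl)oxy]-9-oxobicyclo[3.3.1]non-7-en-3-yl]dodec-2-enamide | CCCCCCCCC/C=C/C(=O)N[C@H]1C[C@@]2(OCc3ccc(OC)cc3)C(=O)[C@@H]([C@H]1O[Si](C)(C)C(C)(C)C)[C@H](O)C=C2 | intermediate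
18 | (E)-N-[7,8-exo-epoxy-4-(tert-butyldimethylsilyloxy)-6-exo-hydroxy-1-[(4-methoxybenzyl)oxy]-9-oxobicyclo[3.3.1]nonan-3-yl]dodec-2-enamide | CCCCCCCCC/C=C/C(=O)N[C@H]1C[C@@]2(OCc3ccc(OC)cc3)C(=O)[C@@H]([C@H]1O[Si](C)(C)C(C)(C)C)[C@H](O)[C@@H]3O[C@@H]32 | intermediate
19 | (E)-N-[7,8-exo-epoxy-4-(tert-butyldimethylsilyloxy)-6-exo-methoxy-1-[(4-methoxybenzyl)oxy]-9-oxobicyclo[3.3.1]nonan-3-yl]dodec-2-enamide | CCCCCCCCC/C=C/C(=O)N[C@H]1C[C@@]2(OCc3ccc(OC)cc3)C(=O)[C@@H]([C@H]1O[Si](C)(C)C(C)(C)C)[C@H](OC)[C@@H]3O[C@@H]32 | intermediate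
20 | (E)-N-[7,8-exo-epoxy-4-(tert-butyldimethylsilyloxy)-1-hydroxy-6-exo-methoxy-9-oxobicyclo[3.3.1]nonan-3-yl]dodec-2-enamide | CCCCCCCCC/C=C/C(=O)N[C@H]1C[C@@]2(O)C(=O)[C@@H]([C@H]1O[Si](C)(C)C(C)(C)C)[C@H](OC)[C@@H]3O[C@@H]32 | intermediate
21 | (E)-N-[(1S,3S,4R,5S,6S,7S,8S)-7,8-epoxy-1,4-dihydroxy-6-methoxy-9-oxobicyclo[3.3.1]nonan-3-yl]dodec-2-enamide | CCCCCCCCC/C=C/C(=O)N[C@H]1C[C@@]2(O)C(=O)[C@@H]([C@H]1O)[C@H](OC)[C@@H]1O[C@@H]12 | target

**Step count and risks**

Total step count: 14. Longest linear sequence: 12 steps (steps 1, 2 and 5–14 from cyclohexane-1,3-dione; equally steps 3–14 from the acetal).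

Steps most likely to fail:

Step 5. The amino acid may engage the hindered ring ketones so slowly that uncatalysed or base-mediated closure competes. It may also discriminate the two enantiotopic ketones poorly, or C3 may not equilibrate before ring closure. Any of these would erode enantiomeric purity and the C3/C4 relationship. The fallback replaces asymmetric catalysis by racemic synthesis and resolution. It sets out from 4 and 7: the Michael stage is run alone (Et3N, DMSO) and 8 is isolated. Ring closure with an achiral primary ammonium salt (benzylammonium acetate, DMSO, 40 °C) follows the same enamine pathway and should give the same relative configuration, so 9 is formed as a racemate together with its antipode (1R,3R,4S,5S)-4-hydroxy-1-[(4-methoxybenzyl)oxy]-3-phthalimidobicyclo[3.3.1]nonane-8,9-dione F1. The antipodes are separated by preparative supercritical-fluid chromatography on an amylose tris(3,5-dimethylphenylcarbamate) phase, and the route is rejoined at 9.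

Step 9. Hydrazine may condense with the C9 ketone as well, the phthalimide may be cleaved only in part during the time the transposition needs, and adventitious diimide may reduce the new alkene. The fallback avoids hydrazine and sets out from 12.
- SmI2 (2.2 equiv, THF/MeOH, −90 °C) should open the oxirane reductively at C7 to the β-hydroxy ketone F2 with the exo C6–OH intact.
- Me3OBF4 with 1,8-bis(dimethylamino)naphthalene gives the β-methoxy ketone F3.
- KN(SiMe3)2 and PhNTf2 at −78 °C give the C7=C8 enol triflate F4.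
- Palladium-catalysed formate reduction (Pd(OAc)2, PPh3, HCO2H, Bu3N, DMF, 60 °C) gives the phthalimido allylic methyl ether F5.
- Methylamine in EtOH removes the phthaloyl group to give the amine F6, which is coupled with 15 as in step 10 to the amide F7.
- Dimethyldioxirane in acetone should epoxidise C7=C8 from the open exo face, and the route is rejoined at 19.

Step 12. The hindered C6 alcohol may react slowly under silver oxide, and alkylation of the secondary amide may then compete. The fallback keeps the nitrogen as a carbamate during methylation and sets out from 14.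
- Allyl chloroformate and NaHCO3 give the allyl carbamate F8.
- VO(acac)2/tert-butyl hydroperoxide gives the exo epoxy alcohol F9.
- Me3OBF4 with 1,8-bis(dimethylamino)naphthalene, which does not alkylate a carbamate N–H, gives the methyl ether F10.
- Pd(PPh3)4 with PhSiH3 frees the amine F11.
- Coupling with 15 as in step 10 rejoins the route at 19.

Further compounds
F1 | step 5 | (1R,3R,4S,5S)-4-hydroxy-1-[(4-methoxybenzyl)oxy]-3-phthalimidobicyclo[3.3.1]nonane-8,9-dione | O=C1c2ccccc2C(=O)N1[C@@H]1C[C@]2(OCc3ccc(OC)cc3)C(=O)[C@H]([C@@H]1O)CCC2=O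
F2 | step 9 | 4-(tert-butyldimethylsilyloxy)-6-exo-hydroxy-1-[(4-methoxybenzyl)oxy]-3-phthalimidobicyclo[3.3.1]nonane-8,9-dione | O=C1c2ccccc2C(=O)N1[C@H]1C[C@@]2(OCc3ccc(OC)cc3)C(=O)[C@@H]([C@H]1O[Si](C)(C)C(C)(C)C)[C@H](O)CC2=O
F3 | step 9 | 4-(tert-butyldimethylsilyloxy)-6-exo-methoxy-1-[(4-methoxybenzyl)oxy]-3-phthalimidobicyclo[3.3.1]nonane-8,9-dione | O=C1c2ccccc2C(=O)N1[C@H]1C[C@@]2(OCc3ccc(OC)cc3)C(=O)[C@@H]([C@H]1O[Si](C)(C)C(C)(C)C)[C@H](OC)CC2=O
F4 | step 9 | 4-(tert-butyldimethylsilyloxy)-6-exo-methoxy-1-[(4-methoxybenzyl)oxy]-9-oxo-3-phthalimidobicyclo[3.3.1]non-7-en-8-yl trifluoromethanesulfonate | O=C1c2ccccc2C(=O)N1[C@H]1C[C@@]2(OCc3ccc(OC)cc3)C(=O)[C@@H]([C@H]1O[Si](C)(C)C(C)(C)C)[C@H](OC)C=C2OS(=O)(=O)C(F)(F)F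
F5 | step 9 | 4-(tert-butyldimethylsilyloxy)-6-exo-methoxy-1-[(4-methoxybenzyl)oxy]-3-phthalimidobicyclo[3.3.1]non-7-en-9-one | O=C1c2ccccc2C(=O)N1[C@H]1C[C@@]2(OCc3ccc(OC)cc3)C(=O)[C@@H]([C@H]1O[Si](C)(C)C(C)(C)C)[C@H](OC)C=C2
F6 | step 9 | 3-amino-4-(tert-butyldimethylsilyloxy)-6-exo-methoxy-1-[(4-methoxybenzyl)oxy]bicyclo[3.3.1]non-7-en-9-one | N[C@H]1C[C@@]2(OCc3ccc(OC)cc3)C(=O)[C@@H]([C@H]1O[Si](C)(C)C(C)(C)C)[C@H](OC)C=C2
F7 | step 9 | (E)-N-[4-(tert-butyldimethylsilyloxy)-6-exo-methoxy-1-[(4-methoxybenzyl)oxy]-9-oxobicyclo[3.3.1]non-7-en-3-yl]dodec-2-enamide | CCCCCCCCC/C=C/C(=O)N[C@H]1C[C@@]2(OCc3ccc(OC)cc3)C(=O)[C@@H]([C@H]1O[Si](C)(C)C(C)(C)C)[C@H](OC)C=C2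
F8 | step 12 | allyl N-[4-(tert-butyldimethylsilyloxy)-6-exo-hydroxy-1-[(4-methoxybenzyl)oxy]-9-oxobicyclo[3.3.1]non-7-en-3-yl]carbamate | C=CCOC(=O)N[C@H]1C[C@@]2(OCc3ccc(OC)cc3)C(=O)[C@@H]([C@H]1O[Si](C)(C)C(C)(C)C)[C@H](O)C=C2
F9 | step 12 | allyl N-[7,8-exo-epoxy-4-(tert-butyldimethylsilyloxy)-6-exo-hydroxy-1-[(4-methoxybenzyl)oxy]-9-oxobicyclo[3.3.1]nonan-3-yl]carbamate | C=CCOC(=O)N[C@H]1C[C@@]2(OCc3ccc(OC)cc3)C(=O)[C@@H]([C@H]1O[Si](C)(C)C(C)(C)C)[C@H](O)[C@@H]3O[C@@H]32
F10 | step 12 | allyl N-[7,8-exo-epoxy-4-(tert-butyldimethylsilyloxy)-6-exo-methoxy-1-[(4-methoxybenzyl)oxy]-9-oxobicyclo[3.3.1]nonan-3-yl]carbamate | C=CCOC(=O)N[C@H]1C[C@@]2(OCc3ccc(OC)cc3)C(=O)[C@@H]([C@H]1O[Si](C)(C)C(C)(C)C)[C@H](OC)[C@@H]3O[C@@H]32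
F11 | step 12 | 3-amino-7,8-exo-epoxy-4-(tert-butyldimethylsilyloxy)-6-exo-methoxy-1-[(4-methoxybenzyl)oxy]bicyclo[3.3.1]nonan-9-one | N[C@H]1C[C@@]2(OCc3ccc(OC)cc3)C(=O)[C@@H]([C@H]1O[Si](C)(C)C(C)(C)C)[C@H](OC)[C@@H]3O[C@@H]32
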